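**Plan**
1. Ring numbering: C1(=O), C2(OMe), C3H, C4(=O), C5H, C6(side chain C1'–C15'). The quinone is traced back through hydroquinone 20 to benzaldehyde 18, in which C1 carries CHO in place of oxygen (Dakin exchange).
2. The ring of 18 is cut at C5–C6 and at C1–C2. This gives a two-carbon ynal 9 (C6≡C1–CHO, bearing the complete acetoxy side chain) and a four-carbon diene 15 (C2–C3–C4–C5), joined in one Diels–Alder/aromatisation event.
3. Enabling feature: in the six-membered ring the oxygens on C2 and C4 stand 1,3 (acetoacetate or polyketide pattern), so C2–C5 is a 1,1-dimethoxy-3-silyloxybutadiene with nucleophilic C5. C1 is the one oxygenated carbon that breaks this alternation, and it lies where the alkyne needs its acceptor; the formyl helper activates first and is later exchanged for that oxygen, much as nature hydroxylates a resorcylic precursor.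
4. Side chain cuts: C6–C1' (epoxide opening by an alkynyllithium) and C3'–C4' (C12 Grignard reagent on a C3 epoxide).
5. Forward order: C12 + C3 gives epoxide 4; a C3 alkyne gives 7; then acetate and ynal 9. Diene 15 takes three steps from acetyl chloride, the only ring arises in step 8, and two oxidations end the route.
6. Stereochemistry: the single (R) centre is bought with (R)-epichlorohydrin. Its C–O bond is never broken and no later step touches it.

Key step: step 8

Remark: CIP analysis of the given SMILES (OAc > CH2–quinone > tridecyl > H) gives the (R) configuration. Compounds 1, 2, 5, 10 and 11 are taken as catalogue chemicals.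

**Step 1**
Reactants: 1 (R)-epichlorohydrin; 2 dodecylmagnesium bromide
Product: 4 (R)-2-tridecyloxirane, via chlorohydrin 3 (not isolated)
Conditions: CuI (10 mol %), THF, −40 → 0 °C; then 5 M aq. NaOH, rt
Reagents that add atoms: none
Why: Copper-catalysed Grignard opening of a terminal epoxide takes place at the unsubstituted ring carbon and the alkoxide then closes on CH2Cl (intramolecular Williamson reaction), so the C–O bond of the stereocentre is never broken and the (R) configuration of 1 is carried into 4.

**Step 2**
Reactants: 4 (R)-2-tridecyloxirane; 5 3,3-diethoxyprop-1-yne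
Product: 7 (R)-1,1-diethoxyoctadec-2-yn-5-ol, via lithium acetylide 6 (not isolated)
Conditions: 5, n-BuLi, THF, −78 °C; BF3·OEt2; then 4, −78 °C; aq. NH4Cl
Reagents that add atoms: none
Why: Yamaguchi–Hirao alkynylation, in which the BF3-activated terminal epoxide is opened by the alkynyllithium in SN2 fashion at CH2 only, leaves the carbinol centre (R) and, at −78 °C, the deactivated propargylic acetal untouched.

**Step 3**
Reactants: 7 (R)-1,1-diethoxyoctadec-2-yn-5-ol
Product: 8 (R)-1,1-diethoxyoctadec-2-yn-5-yl acetate
Conditions: Ac2O, pyridine, DMAP (cat.), CH2Cl2, rt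
Reagents that add atoms: acetic anhydride, CC(=O)OC(C)=O
Why: DMAP-catalysed O-acylation of a secondary alcohol proceeds with retention and installs the acetate of the target early, because it tolerates every later step.

**Step 4**
Reactants: 8 (R)-1,1-diethoxyoctadec-2-yn-5-yl acetate
Product: 9 (R)-1-oxooctadec-2-yn-5-yl acetate (5-acetoxyoctadec-2-ynal)
Conditions: TFA–H2O (9:1), CH2Cl2, 0 °C → rt
Reagents that add atoms: water, O
Why: Acid-catalysed acetal hydrolysis frees the acceptor group of the dienophile under conditions in which a secondary acetate is stable and no base is present that could trigger loss of acetic acid.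

**Step 5**
Reactants: 10 acetyl chloride; 11 1,1-dichloroethene
Product: 13 4,4-dichlorobut-3-en-2-one, via trichloroketone 12 (not isolated)
Conditions: AlCl3, CH2Cl2, 0 °C → rt; ice/HCl work-up; distillation (−HCl)
Reagents that add atoms: none
Why: In this Friedel–Crafts-type (Kondakov) acylation of an alkene the acylium ion adds to the CH2 terminus of 11, chloride capture of the chlorine-stabilised cation gives 12, and its acidic α-hydrogen allows loss of HCl to the conjugated enone.

**Step 6**
Reactants: 13 4,4-dichlorobut-3-en-2-one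
Product: 14 4,4-dimethoxybut-3-en-2-one
Conditions: NaOMe (2.1 equiv), MeOH, 0 °C → rt; distillation
Reagents that add atoms: sodium methoxide, [Na+].[O-]C
Why: Two successive addition–elimination events (vinylic substitution) at the β-carbon of the enone replace both chlorides by methoxide and give the acyl ketene acetal.

**Step 7**
Reactants: 14 4,4-dimethoxybut-3-en-2-one
Product: 15 1,1-dimethoxy-3-(trimethylsilyloxy)buta-1,3-diene
Conditions: Me3SiCl, Et3N, ZnCl2 (cat.), PhMe, 40 °C; filtration, distillation, used at once
Reagents that add atoms: chlorotrimethylsilane, C[Si](C)(C)Cl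
Why: Soft enolisation–silylation of a methyl ketone, as used for 1-methoxy-3-silyloxybutadienes, can give only one silyl dienol ether because the methyl group is the sole enolisable position.

**Step 8**
Reactants: 9 (R)-1-oxooctadec-2-yn-5-yl acetate; 15 1,1-dimethoxy-3-(trimethylsilyloxy)buta-1,3-diene
Product: 18 (R)-1-(2-formyl-5-hydroxy-3-methoxyphenyl)pentadecan-2-yl acetate, via cycloadduct 16 (not isolated), via aryl silyl ether 17 (not isolated)
Conditions: 15 (2.5 equiv), PhMe, Ar, rt → 80 °C; then THF/0.1 M HCl, 0 °C
Reagents that add atoms: none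
Why: This is a normal-electron-demand Diels–Alder reaction in which the CH2 terminus of 15 (largest HOMO coefficient, pushed by the 3-silyloxy group and vinylogously by both 1-methoxy groups) bonds to the β-alkynyl carbon of 9 while the C(OMe)2 terminus bonds to the formyl-bearing α-carbon, concerted but strongly asynchronous (limiting case: Mukaiyama–Michael addition followed by collapse of the allenolate on the dimethoxycarbenium ion). The closest known reaction type is the cycloaddition–aromatisation of 1,1-dialkoxy-3-silyloxybutadienes with acetylenic carbonyl compounds to give resorcinol derivatives. The one ring closed, the six-membered carbocycle, arises by intermolecular [4+2] closure with both σ-bonds made in one suprafacial approach, after which cyclohexa-1,4-diene 16 loses one methanol by 1,4-elimination (driven by aromatisation), keeps the other as the methoxy group of the target, and dilute acid removes the silyl group of 17. No new stereocentre is formed, and the (R)-acetoxy centre, two atoms away from the alkyne, takes no part. The step needs regioselectivity, which the matched polarisation of both partners secures (only the 2-methoxy-4-hydroxy-6-alkyl benzaldehyde can arise), and chemoselectivity for C≡C over C=O, which the absence of any Lewis acid secures because hetero-Diels–Alder and aldol addition to the aldehyde are slow without one.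

**Step 9**
Reactants: 18 (R)-1-(2-formyl-5-hydroxy-3-methoxyphenyl)pentadecan-2-yl acetate
Product: 20 (R)-1-(2,5-dihydroxy-3-methoxyphenyl)pentadecan-2-yl acetate, via aryl formate 19 (not isolated)
Conditions: mCPBA (1.05 equiv), CH2Cl2, 0 °C → rt; then Et3N, MeOH, Ar, 0 °C
Reagents that add atoms: 3-chloroperoxybenzoic acid (mCPBA), O=C(OO)c1cccc(Cl)c1
Why: In this Baeyer–Villiger (Dakin-type) oxidation the Criegee adduct of an aldehyde on a ring bearing ortho-OMe and para-OH migrates the aryl group, and the resulting aryl formate undergoes methanolysis much faster than the secondary alkyl acetate.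

**Step 10**
Reactants: 20 (R)-1-(2,5-dihydroxy-3-methoxyphenyl)pentadecan-2-yl acetate
Product: 21 target
Conditions: Ag2O, MgSO4, Et2O, rt, dark
Reagents that add atoms: none
Why: Two-electron oxidation of a hydroquinone to the p-benzoquinone by Ag2O is fast under neutral anhydrous conditions that leave the acetate and the stereocentre alone.

**Compound list**
1 | (R)-epichlorohydrin | ClC[C@H]1CO1 | starting material
2 | dodecylmagnesium bromide | CCCCCCCCCCCC[Mg]Br | starting material
3 | (R)-1-chloropentadecan-2-ol (present as its bromomagnesium alkoxide) | ClC[C@H](O)CCCCCCCCCCCCC | intermediate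
4 | (R)-2-tridecyloxirane | CCCCCCCCCCCCC[C@@H]1CO1 | intermediate
5 | 3,3-diethoxyprop-1-yne | C#CC(OCC)OCC | starting material
6 | (3,3-diethoxyprop-1-yn-1-yl)lithium | [Li]C#CC(OCC)OCC | intermediate
7 | (R)-1,1-diethoxyoctadec-2-yn-5-ol | CCCCCCCCCCCCC[C@H](CC#CC(OCC)OCC)O | intermediate
8 | (R)-1,1-diethoxyoctadec-2-yn-5-yl acetate | CCCCCCCCCCCCC[C@H](CC#CC(OCC)OCC)OC(C)=O | intermediate
9 | (R)-1-oxooctadec-2-yn-5-yl acetate | CCCCCCCCCCCCC[C@H](CC#CC=O)OC(C)=O | intermediate
10 | acetyl chloride | CC(=O)Cl | starting material
11 | 1,1-dichloroethene | C=C(Cl)Cl | starting material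
12 | 4,4,4-trichlorobutan-2-one | CC(=O)CC(Cl)(Cl)Cl | intermediate
13 | 4,4-dichlorobut-3-en-2-one | CC(=O)C=C(Cl)Cl | intermediate
14 | 4,4-dimethoxybut-3-en-2-one | CC(=O)C=C(OC)OC | intermediate
15 | 1,1-dimethoxy-3-(trimethylsilyloxy)buta-1,3-diene | C=C(O[Si](C)(C)C)C=C(OC)OC | intermediate
16 | (R)-1-[2-formyl-3,3-dimethoxy-5-(trimethylsilyloxy)cyclohexa-1,4-dien-1-yl]pentadecan-2-yl acetate | CCCCCCCCCCCCC[C@H](CC1=C(C=O)C(OC)(OC)C=C(O[Si](C)(C)C)C1)OC(C)=O | intermediate
17 | (R)-1-[2-formyl-3-methoxy-5-(trimethylsilyloxy)phenyl]pentadecan-2-yl acetate | CCCCCCCCCCCCC[C@H](Cc1cc(O[Si](C)(C)C)cc(OC)c1C=O)OC(C)=O | intermediate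
18 | (R)-1-(2-formyl-5-hydroxy-3-methoxyphenyl)pentadecan-2-yl acetate | CCCCCCCCCCCCC[C@H](Cc1cc(O)cc(OC)c1C=O)OC(C)=O | intermediate
19 | (R)-1-[2-(formyloxy)-5-hydroxy-3-methoxyphenyl]pentadecan-2-yl acetate | CCCCCCCCCCCCC[C@H](Cc1cc(O)cc(OC)c1OC=O)OC(C)=O | intermediate
20 | (R)-1-(2,5-dihydroxy-3-methoxyphenyl)pentadecan-2-yl acetate | CCCCCCCCCCCCC[C@H](Cc1cc(O)cc(OC)c1O)OC(C)=O | intermediate
21 | (R)-1-(5-methoxy-3,6-dioxocyclohexa-1,4-dien-1-yl)pentadecan-2-yl acetate | CCCCCCCCCCCCC[C@H](CC1=CC(=O)C=C(OC)C1=O)OC(C)=O | target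

Total step count: 10. Longest linear sequence: 7 steps (1, 2, 3, 4, 8, 9, 10).

**Steps most likely to fail**

**Step 8.**
- What may go wrong: attack of the very nucleophilic diene on the aldehyde carbonyl (hetero-Diels–Alder or aldol-type addition), protodesilylation of the diene by the methanol that aromatisation releases, or thermal loss of acetic acid from the ynal before cycloaddition.
- Fallback (sets out from 4, comes back at 21): the ring is bought instead of built.
  - Commercial 1-bromo-3,5-dimethoxybenzene is converted with Mg in THF into (3,5-dimethoxyphenyl)magnesium bromide F1.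
  - F1 opens epoxide 4 at CH2 under CuI catalysis to give (R)-1-(3,5-dimethoxyphenyl)pentadecan-2-ol F2.
  - Acetylation (Ac2O, pyridine, DMAP) gives (R)-1-(3,5-dimethoxyphenyl)pentadecan-2-yl acetate F3.
  - Vilsmeier–Haack formylation (POCl3, DMF) should go ortho to the alkyl group and para to a methoxy group, to give (R)-1-(2-formyl-3,5-dimethoxyphenyl)pentadecan-2-yl acetate F4.
  - Baeyer–Villiger oxidation with mCPBA gives (R)-1-[2-(formyloxy)-3,5-dimethoxyphenyl]pentadecan-2-yl acetate F5.
  - Brief methanolysis (Et3N, MeOH) gives (R)-1-(2-hydroxy-3,5-dimethoxyphenyl)pentadecan-2-yl acetate F6.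
  - Oxidative demethylation of this 4-methoxyphenol with (NH4)2Ce(NO3)6 in MeCN/H2O at 0 °C gives 21.

**Step 9.**
- What may go wrong: over-oxidation of the electron-rich free phenol ring by the peracid, or partial loss of the side-chain acetate during formate cleavage.
- Fallback (sets out from 18, comes back at 21): the formyl helper is removed instead of exchanged.
  - Tsuji–Wilkinson decarbonylation with RhCl(PPh3)3 in refluxing xylene gives (R)-1-(3-hydroxy-5-methoxyphenyl)pentadecan-2-yl acetate F7.
  - Teuber oxidation with K2[ON(SO3)2] (Fremy's salt) in acetone/aqueous KH2PO4 places the missing oxygen para to the phenol, between OMe and the side chain, and gives 21 directly.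

**Step 4.**
- What may go wrong: elimination of acetic acid or hydration of the triple bond under the acid strength needed to open the deactivated propargylic acetal.
- Fallback (sets out from 4, comes back at 9): the aldehyde is reached by neutral oxidation instead of hydrolysis.
  - Commercial tert-butyldimethyl(prop-2-yn-1-yloxy)silane is lithiated with n-BuLi to [3-(tert-butyldimethylsilyloxy)prop-1-yn-1-yl]lithium F8.
  - F8 opens 4 in the presence of BF3·OEt2 at −78 °C to give (R)-1-(tert-butyldimethylsilyloxy)octadec-2-yn-5-ol F9.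
  - Acetylation gives (R)-1-(tert-butyldimethylsilyloxy)octadec-2-yn-5-yl acetate F10.
  - HF·pyridine in THF gives (R)-1-hydroxyoctadec-2-yn-5-yl acetate F11.
  - MnO2 in CH2Cl2 oxidises the propargylic alcohol to 9.

**Further compounds**
F1 | step 8 | (3,5-dimethoxyphenyl)magnesium bromide | COc1cc(OC)cc([Mg]Br)c1
F2 | step 8 | (R)-1-(3,5-dimethoxyphenyl)pentadecan-2-ol | CCCCCCCCCCCCC[C@H](Cc1cc(OC)cc(OC)c1)O
F3 | step 8 | (R)-1-(3,5-dimethoxyphenyl)pentadecan-2-yl acetate | CCCCCCCCCCCCC[C@H](Cc1cc(OC)cc(OC)c1)OC(C)=O
F4 | step 8 | (R)-1-(2-formyl-3,5-dimethoxyphenyl)pentadecan-2-yl acetate | CCCCCCCCCCCCC[C@H](Cc1cc(OC)cc(OC)c1C=O)OC(C)=O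
F5 | step 8 | (R)-1-[2-(formyloxy)-3,5-dimethoxyphenyl]pentadecan-2-yl acetate | CCCCCCCCCCCCC[C@H](Cc1cc(OC)cc(OC)c1OC=O)OC(C)=O
F6 | step 8 | (R)-1-(2-hydroxy-3,5-dimethoxyphenyl)pentadecan-2-yl acetate | CCCCCCCCCCCCC[C@H](Cc1cc(OC)cc(OC)c1O)OC(C)=O
F7 | step 9 | (R)-1-(3-hydroxy-5-methoxyphenyl)pentadecan-2-yl acetate | CCCCCCCCCCCCC[C@H](Cc1cc(O)cc(OC)c1)OC(C)=O
F8 | step 4 | [3-(tert-butyldimethylsilyloxy)prop-1-yn-1-yl]lithium | [Li]C#CCO[Si](C)(C)C(C)(C)C
F9 | step 4 | (R)-1-(tert-butyldimethylsilyloxy)octadec-2-yn-5-ol | CCCCCCCCCCCCC[C@H](CC#CCO[Si](C)(C)C(C)(C)C)O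
F10 | step 4 | (R)-1-(tert-butyldimethylsilyloxy)octadec-2-yn-5-yl acetate | CCCCCCCCCCCCC[C@H](CC#CCO[Si](C)(C)C(C)(C)C)OC(C)=O
F11 | step 4 | (R)-1-hydroxyoctadec-2-yn-5-yl acetate | CCCCCCCCCCCCC[C@H](CC#CCO)OC(C)=O
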